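## Retrosynthetic overview

1. Locants follow furo[3,4-c]furan-1-one numbering: C1(=O)–O2–C3(H, syringyl)–C3a(H)–C4H2–O5–C6(H, catechol)–C6a(H). The lactone ring is C1/O2/C3/C3a/C6a and the ether ring is C3a/C4/O5/C6/C6a. H-3, H-3a, H-6 and H-6a all lie on one face, so both aryl groups are endo.
2. The last C–H bonds come from syn hydrogenation of a flat furan lactone, from the face opposite the C3 aryl group. This sets C3a, C6a and C6 together. C3 is the only stereocentre that has to be made separately, by lipase resolution of a propargylic alcohol.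
3. The ether ring is not closed directly. It is made as a furan by two-atom ring expansion of a cyclopropene (C6a/C3a/C4), with the aroyl C6=O5 unit inserted between C6a and C4. The C3 hydroxyl then closes the lactone on an activated C1 ester in the same flask.
4. Enabling feature: C6a carries both C1(=O) and the aryl-bearing C6–O5 unit, which is a masked aroylacetate. C4 is an unsubstituted CH2 and C3a bears the carbinol C3. This is the pattern of a 3-aroylcyclopropene-3-carboxylate built from a terminal alkyne (C4≡C3a–C3) and a diazo aroylacetate (C6, C6a, C1).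
5. Ring order: cyclopropene (step 9), then furan and lactone (both step 10), then saturation (step 11), then desilylation (step 12).

Key step: step 10

Remark on the chemistry: the lipase is assumed to follow the usual size rule for secondary alcohols (aryl large, ethynyl medium), so the (S)-propargylic alcohol is the unreacted enantiomer. TBS = tert-butyldimethylsilyl, TES = triethylsilyl. The ring carbon C6a of the cyclopropenes is left undefined in the SMILES because both epimers are used.

## Route

Step 1
Reactants: 1 syringaldehyde (4-hydroxy-3,5-dimethoxybenzaldehyde)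
Product: 2 4-(tert-butyldimethylsilyloxy)-3,5-dimethoxybenzaldehyde
Conditions: TBSCl, imidazole, DMF, 25 °C
Reagents that add atoms: TBSCl, CC(C)(C)[Si](C)(C)Cl
Why: Standard phenol silylation; the aryl silyl ether should survive the Grignard, carbene, copper and hydrogenation steps and can be removed at the end with buffered fluoride, without acid or base.

Step 2
Reactants: 2 4-(tert-butyldimethylsilyloxy)-3,5-dimethoxybenzaldehyde
Product: 3 rac-1-[4-(tert-butyldimethylsilyloxy)-3,5-dimethoxyphenyl]prop-2-yn-1-ol
Conditions: HC≡CMgBr, THF, −20 to 0 °C; H2O work-up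
Reagents that add atoms: ethynylmagnesium bromide, C#C[Mg]Br
Why: Grignard 1,2-addition to an aromatic aldehyde gives the racemic propargylic alcohol, and no stereocontrol is sought at this stage.

Step 3
Reactants: 3 rac-1-[4-(tert-butyldimethylsilyloxy)-3,5-dimethoxyphenyl]prop-2-yn-1-ol
Product: 4 (1S)-1-[4-(tert-butyldimethylsilyloxy)-3,5-dimethoxyphenyl]prop-2-yn-1-ol
Conditions: Novozym 435 (immobilised Candida antarctica lipase B), vinyl acetate, MTBE, 35 °C, stopped just past half conversion; chromatography
Reagents that add atoms: none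
Why: Lipase-catalysed kinetic resolution by irreversible transesterification, a known reaction of 1-arylprop-2-yn-1-ols, should acetylate the (R)-alcohol and leave the (S)-alcohol, whose carbinol carbon is C3 of the target in its final configuration.

Step 4
Reactants: 4 (1S)-1-[4-(tert-butyldimethylsilyloxy)-3,5-dimethoxyphenyl]prop-2-yn-1-ol
Product: 5 (S)-triethylsilyl ether of 4
Conditions: TESCl, imidazole, CH2Cl2, 0 °C
Reagents that add atoms: TESCl, CC[Si](Cl)(CC)CC
Why: Silylation masks the O–H bond, which would otherwise undergo O–H insertion with the rhodium carbene, and an alkyl TES ether can later be cleaved under acidic fluoride in the presence of aryl TBS ethers.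

Step 5
Reactants: 6 3,4-dihydroxybenzoic acid
Product: 8 3,4-bis(tert-butyldimethylsilyloxy)benzoic acid, via silyl ester 7 (not isolated)
Conditions: TBSCl (3.5 equiv), imidazole, DMF, 25 °C; then AcOH–THF–H2O, 25 °C
Reagents that add atoms: TBSCl, CC(C)(C)[Si](C)(C)Cl
Why: Exhaustive silylation followed by selective hydrolysis of the far more labile silyl ester is the standard way to protect a phenolic acid.

Step 6
Reactants: 8 3,4-bis(tert-butyldimethylsilyloxy)benzoic acid
Product: 9 5-{[3,4-bis(tert-butyldimethylsilyloxy)phenyl](hydroxy)methylidene}-2,2-dimethyl-1,3-dioxane-4,6-dione (acyl Meldrum's acid, enol form)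
Conditions: Meldrum's acid, DCC, DMAP, CH2Cl2, 0 to 25 °C; aq. KHSO4 wash
Reagents that add atoms: Meldrum's acid, CC1(C)OC(=O)CC(=O)O1
Why: Carbodiimide-mediated C-acylation of Meldrum's acid is the usual mild homologation of a carboxylic acid towards a β-keto ester.

Step 7
Reactants: 9 acyl Meldrum's acid
Product: 10 2,2,2-trifluoroethyl 3-[3,4-bis(tert-butyldimethylsilyloxy)phenyl]-3-oxopropanoate
Conditions: CF3CH2OH (5 equiv), toluene, 90 °C, sealed tube
Reagents that add atoms: 2,2,2-trifluoroethanol, OCC(F)(F)F
Why: Thermal alcoholysis of an acyl Meldrum's acid (loss of acetone and CO2) gives the β-keto ester, and the trifluoroethyl group is chosen as an activating ester that has no C–H or aryl site for carbene insertion and leaves again in step 10.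

Step 8
Reactants: 10 trifluoroethyl β-keto ester
Product: 11 2,2,2-trifluoroethyl 2-diazo-3-[3,4-bis(tert-butyldimethylsilyloxy)phenyl]-3-oxopropanoate
Conditions: 4-acetamidobenzenesulfonyl azide, Et3N, MeCN, 0 to 25 °C
Reagents that add atoms: 4-acetamidobenzenesulfonyl azide, CC(=O)Nc1ccc(cc1)S(=O)(=O)N=[N+]=[N-]
Why: Regitz diazo transfer to an active methylene compound proceeds under mild amine base that leaves aryl silyl ethers intact.

Step 9
Reactants: 5 (S)-triethylsilyl ether of 4, 11 diazo aroylacetate
Product: 13 2,2,2-trifluoroethyl 1-[3,4-bis(tert-butyldimethylsilyloxy)benzoyl]-2-{(R)-hydroxy[4-(tert-butyldimethylsilyloxy)-3,5-dimethoxyphenyl]methyl}cycloprop-2-ene-1-carboxylate (both ring-C1 epimers), via TES-protected cyclopropene 12 (not isolated)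
Conditions: Rh2(OAc)4 (2 mol %), CH2Cl2, 40 °C, 11 (2 equiv) added over 10 h; then HF·pyridine, pyridine, THF, 0 °C
Reagents that add atoms: none
Why: Rhodium-carbene [2+1] cycloaddition (cyclopropenation) of a terminal, alkyl-type alkyne with a 2-diazo-1,3-dicarbonyl compound is followed by acidic-fluoride cleavage of the alkyl TES ether; the new quaternary carbon C6a forms as both epimers, which is harmless because it becomes sp2 in step 10, and the carbinol carbon keeps its spatial arrangement (its descriptor changes to R only through CIP priorities).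

Step 10
Reactants: 13 hydroxy cyclopropene
Product: 15 (3R)-6-[3,4-bis(tert-butyldimethylsilyloxy)phenyl]-3-[4-(tert-butyldimethylsilyloxy)-3,5-dimethoxyphenyl]-1H,3H-furo[3,4-c]furan-1-one, via hydroxy furan ester 14 (not isolated)
Conditions: CuI (10 mol %), MeCN (0.05 M), 4 Å MS, 80 °C; then DMAP (20 mol %), 60 °C, same flask
Reagents that add atoms: none
Why: CuI adds across the strained C3a=C4 double bond with iodide on the unsubstituted C4 and copper on C3a, β-carbon elimination then breaks the C6a–C4 σ bond to give a copper enolate of the aroylacetate unit carrying a 2-iodovinyl group, and the ketone-derived enolate oxygen O5 closes on C4 with loss of CuI, so that the three-membered ring C6a/C3a/C4 grows by C6 and O5 into the furan of 14. The closest known reaction type is the CuI-catalysed ring-opening cycloisomerisation of 3-acylcycloprop-1-ene-3-carboxylates made from terminal alkynes to 2,3,4-trisubstituted furans, the cyclopropene counterpart of the Cloke–Wilson rearrangement. The furan closes by a 5-endo-trig oxycupration followed by β-iodide elimination, and the lactone closes by a 5-exo-trig addition–elimination of the C3 hydroxyl at the C1 trifluoroethyl ester, which DMAP catalyses and which the good leaving group, the dilute aprotic medium and the sieves should make irreversible despite the strain of the 5-5-fused furan. No stereocentre is created: the stereorandom C6a becomes sp2, and C3 keeps its configuration because neither its C–O nor its C–H bond is touched and no acid is present. The step needs cleavage of C6a–C4 rather than C6a–C3a (2,3,4- against 2,3,5-substitution) and closure through the ketone rather than the ester oxygen; the first is secured by iodide attack at the only unhindered ring carbon next to the bulky carbinol substituent, the second by the higher nucleophilicity of the aryl ketone enolate oxygen compared with the electron-poor ester. Release of cyclopropene strain and gain of aromaticity drive the sequence, and its product is the flat template with a single stereocentre that step 11 requires.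

Step 11
Reactants: 15 furan lactone
Product: 16 (3S,3aS,6S,6aR)-6-[3,4-bis(tert-butyldimethylsilyloxy)phenyl]-3-[4-(tert-butyldimethylsilyloxy)-3,5-dimethoxyphenyl]tetrahydro-1H,3H-furo[3,4-c]furan-1-one
Conditions: H2 (50 bar), 5 % Rh/Al2O3, EtOAc, 25 °C
Reagents that add atoms: none
Why: Heterogeneous syn hydrogenation of a 2-arylfuran, a reaction type known to give all-cis tetrahydrofurans, should deliver all hydrogen to the face of the flat bicycle opposite the C3 aryl group, so that H-3a, H-6a and H-6 end up cis to H-3 (cis ring fusion, both aryl groups endo), and rhodium is chosen because it saturates furans with little benzylic C–O hydrogenolysis while the hindered silylated arenes should stay intact.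

Step 12
Reactants: 16 tris-TBS ether of the target
Product: 17 (3S,3aS,6S,6aR)-6-(3,4-dihydroxyphenyl)-3-(4-hydroxy-3,5-dimethoxyphenyl)tetrahydro-1H,3H-furo[3,4-c]furan-1-one (target)
Conditions: TBAF (3.3 equiv), AcOH (3.6 equiv), THF, 0 °C, argon; pH 6 buffer work-up
Reagents that add atoms: none
Why: Fluoride cleavage of the three aryl silyl ethers is buffered with acetic acid so that no free phenoxide can expel the C3 carboxylate or O5 as a quinone methide, which should preserve the kinetically formed endo,endo configuration.

## Compound list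

1 | syringaldehyde | COc1cc(C=O)cc(OC)c1O | starting material
2 | 4-(tert-butyldimethylsilyloxy)-3,5-dimethoxybenzaldehyde | COc1cc(C=O)cc(OC)c1O[Si](C)(C)C(C)(C)C | intermediate
3 | rac-1-[4-(TBSO)-3,5-dimethoxyphenyl]prop-2-yn-1-ol | COc1cc(C(O)C#C)cc(OC)c1O[Si](C)(C)C(C)(C)C | intermediate
4 | (1S)-1-[4-(TBSO)-3,5-dimethoxyphenyl]prop-2-yn-1-ol | COc1cc([C@H](C#C)O)cc(OC)c1O[Si](C)(C)C(C)(C)C | intermediate
5 | (S)-triethylsilyl ether of 4 | COc1cc([C@H](C#C)O[Si](CC)(CC)CC)cc(OC)c1O[Si](C)(C)C(C)(C)C | intermediate
6 | 3,4-dihydroxybenzoic acid | OC(=O)c1ccc(O)c(O)c1 | starting material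
7 | tert-butyldimethylsilyl 3,4-bis(TBSO)benzoate | CC(C)(C)[Si](C)(C)OC(=O)c1ccc(O[Si](C)(C)C(C)(C)C)c(O[Si](C)(C)C(C)(C)C)c1 | intermediate
8 | 3,4-bis(TBSO)benzoic acid | OC(=O)c1ccc(O[Si](C)(C)C(C)(C)C)c(O[Si](C)(C)C(C)(C)C)c1 | intermediate
9 | acyl Meldrum's acid (enol form) | CC1(C)OC(=O)C(=C(O)c2ccc(O[Si](C)(C)C(C)(C)C)c(O[Si](C)(C)C(C)(C)C)c2)C(=O)O1 | intermediate
10 | 2,2,2-trifluoroethyl 3-[3,4-bis(TBSO)phenyl]-3-oxopropanoate | O=C(CC(=O)OCC(F)(F)F)c1ccc(O[Si](C)(C)C(C)(C)C)c(O[Si](C)(C)C(C)(C)C)c1 | intermediate
11 | 2,2,2-trifluoroethyl 2-diazo-3-[3,4-bis(TBSO)phenyl]-3-oxopropanoate | [N-]=[N+]=C(C(=O)OCC(F)(F)F)C(=O)c1ccc(O[Si](C)(C)C(C)(C)C)c(O[Si](C)(C)C(C)(C)C)c1 | intermediate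
12 | TES-protected cyclopropene (carbinol R, both ring-C1 epimers) | COc1cc([C@H](C2=CC2(C(=O)OCC(F)(F)F)C(=O)c2ccc(O[Si](C)(C)C(C)(C)C)c(O[Si](C)(C)C(C)(C)C)c2)O[Si](CC)(CC)CC)cc(OC)c1O[Si](C)(C)C(C)(C)C | intermediate
13 | hydroxy cyclopropene (carbinol R, both ring-C1 epimers) | COc1cc([C@H](C2=CC2(C(=O)OCC(F)(F)F)C(=O)c2ccc(O[Si](C)(C)C(C)(C)C)c(O[Si](C)(C)C(C)(C)C)c2)O)cc(OC)c1O[Si](C)(C)C(C)(C)C | intermediate
14 | 2,2,2-trifluoroethyl 2-[3,4-bis(TBSO)phenyl]-4-{(R)-hydroxy[4-(TBSO)-3,5-dimethoxyphenyl]methyl}furan-3-carboxylate | COc1cc([C@H](c2coc(-c3ccc(O[Si](C)(C)C(C)(C)C)c(O[Si](C)(C)C(C)(C)C)c3)c2C(=O)OCC(F)(F)F)O)cc(OC)c1O[Si](C)(C)C(C)(C)C | intermediate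
15 | (3R)-furan lactone | COc1cc([C@H]2OC(=O)c3c2coc3-c2ccc(O[Si](C)(C)C(C)(C)C)c(O[Si](C)(C)C(C)(C)C)c2)cc(OC)c1O[Si](C)(C)C(C)(C)C | intermediate
16 | (3S,3aS,6S,6aR)-tris-TBS ether of the target | COc1cc([C@H]2OC(=O)[C@@H]3[C@H]2CO[C@@H]3c2ccc(O[Si](C)(C)C(C)(C)C)c(O[Si](C)(C)C(C)(C)C)c2)cc(OC)c1O[Si](C)(C)C(C)(C)C | intermediate
17 | CNP0224550.1 | COc1cc([C@H]2OC(=O)[C@@H]3[C@H]2CO[C@@H]3c2ccc(O)c(O)c2)cc(OC)c1O | target

## Step count and risks

Total step count: 12.

Longest linear sequence: 8 steps (1–4, then 9–12). The branch 5–8, then 9–12, is equally long.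

The three steps most likely to fail are listed below.

**Step 11.**
- Saturation may stall at the tetrasubstituted C6=C6a bond.
- Facial selectivity may erode if the partly reduced intermediate desorbs.
- Prolonged exposure may lead to hydrogenolysis of the benzylic C–O bonds or to arene reduction.
- The fallback sets out from 15 and returns at 16. The catalytic reduction is stopped after one equivalent of hydrogen (1 bar H2, 5 % Rh/Al2O3, EtOAc), which should saturate only the enol-ether C3a=C4 bond anti to the C3 aryl group and give the dihydrofuran lactone F1.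
- The remaining vinylogous carbonate is then reduced by ionic hydrogenation (Et3SiH, CF3CO2H, CH2Cl2, −40 °C). Protonation at C6a and hydride delivery to the C6 oxocarbenium ion should both occur from the convex face of the bicycle, which leads to 16.

**Step 9.**
- Carbene dimerisation, Wolff rearrangement or premature rhodium-catalysed isomerisation of the cyclopropene may outrun the intermolecular addition to the hindered, inductively deactivated alkyne.
- The fallback sets out from 4, with 9 as acyl donor, and returns at 15. It replaces the intermolecular union by a tethered one.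
- Heating 4 with 9 in toluene (100 °C) should give the propargyl β-keto ester F2. Regitz diazo transfer (4-acetamidobenzenesulfonyl azide, Et3N, MeCN) should give the diazo ester F3.
- Rh2(OAc)4 in benzene at 80 °C should then trigger the known carbene–alkyne cascade of 2-alkynyl 2-diazo-3-oxoalkanoates. The carbene adds to the tethered alkyne, and the aroyl oxygen attacks the resulting vinyl carbene, which delivers 15 directly.

**Step 10.**
- The free hydroxyl may interfere with the organocopper intermediates.
- The sequence may stall at the hydroxy ester because the 5-5-fused lactone is strained.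
- Aryl silyl groups may be lost during prolonged heating with DMAP and the liberated alcohol.
- The fallback sets out from 12, isolated before desilylation, and returns at 15. It separates the events and closes the lactone by acid activation.
- CuI in MeCN at 80 °C should convert 12 into the TES-protected furan ester F4, and HF·pyridine then gives 14, which is isolated.
- Me3SnOH in 1,2-dichloroethane at 60 °C cleaves the trifluoroethyl ester to the hydroxy acid F5. Yamaguchi lactonisation (2,4,6-trichlorobenzoyl chloride, Et3N, DMAP, toluene) then closes the ring to 15 with retention at C3.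

## Further compounds

F1 | step 11 | (3S,3aS)-6-[3,4-bis(TBSO)phenyl]-3-[4-(TBSO)-3,5-dimethoxyphenyl]-3a,4-dihydro-1H,3H-furo[3,4-c]furan-1-one | COc1cc([C@H]2OC(=O)C3=C(c4ccc(O[Si](C)(C)C(C)(C)C)c(O[Si](C)(C)C(C)(C)C)c4)OC[C@@H]23)cc(OC)c1O[Si](C)(C)C(C)(C)C
F2 | step 9 | (1S)-1-[4-(TBSO)-3,5-dimethoxyphenyl]prop-2-yn-1-yl 3-[3,4-bis(TBSO)phenyl]-3-oxopropanoate | COc1cc([C@H](C#C)OC(=O)CC(=O)c2ccc(O[Si](C)(C)C(C)(C)C)c(O[Si](C)(C)C(C)(C)C)c2)cc(OC)c1O[Si](C)(C)C(C)(C)C
F3 | step 9 | (1S)-1-[4-(TBSO)-3,5-dimethoxyphenyl]prop-2-yn-1-yl 2-diazo-3-[3,4-bis(TBSO)phenyl]-3-oxopropanoate | COc1cc([C@H](C#C)OC(=O)C(=[N+]=[N-])C(=O)c2ccc(O[Si](C)(C)C(C)(C)C)c(O[Si](C)(C)C(C)(C)C)c2)cc(OC)c1O[Si](C)(C)C(C)(C)C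
F4 | step 10 | 2,2,2-trifluoroethyl 2-[3,4-bis(TBSO)phenyl]-4-{(R)-[4-(TBSO)-3,5-dimethoxyphenyl](triethylsilyloxy)methyl}furan-3-carboxylate | COc1cc([C@H](c2coc(-c3ccc(O[Si](C)(C)C(C)(C)C)c(O[Si](C)(C)C(C)(C)C)c3)c2C(=O)OCC(F)(F)F)O[Si](CC)(CC)CC)cc(OC)c1O[Si](C)(C)C(C)(C)C
F5 | step 10 | 2-[3,4-bis(TBSO)phenyl]-4-{(R)-hydroxy[4-(TBSO)-3,5-dimethoxyphenyl]methyl}furan-3-carboxylic acid | COc1cc([C@H](c2coc(-c3ccc(O[Si](C)(C)C(C)(C)C)c(O[Si](C)(C)C(C)(C)C)c3)c2C(=O)O)O)cc(OC)c1O[Si](C)(C)C(C)(C)C
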